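Amounts of L are what differs among these flasks: the charges run from 0.015 M in zeta to 0.20 M in beta, under the same held D.

| flask | L | D | remark | time |
|---|---|---|---|---|
| noon | 0.012 M | 5.7 mM (held) | run made earlier |  |
| winter | 0.13 M | 5.7 mM (held) | run made earlier |  |
| beta | 0.20 M | 5.7 mM (held) |  | 8.0 d |
| theta | 0.050 M | 5.7 mM (held) |  | 8.0 d |
| alpha | 0.080 M | 5.7 mM (held) |  | 8.0 d |
| zeta | 0.015 M | 5.7 mM (held) |  | 8.0 d |
| eta | 0.10 M | 5.7 mM (held) |  | 8.0 d |

* the flasks by amount of Z, in percent of the L charged, highest first, at 8.0 d (beta / theta / alpha / zeta / eta)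
* the same order at 20 h (beta / theta / alpha / zeta / eta)
* the amount of Z, in percent of the L charged of the flask you put first, at 8.0 d
* the amount of Z, in percent of the L charged of the flask you put last, at 8.0 d

| run | time / d | Z / % | L / % |
|---|---|---|---|
| noon | 0.625 | 59 | 4 |
| noon | 1.25 | 56 | 0 |
| noon | 2.08 | 63 | 0 |
| noon | 2.50 | 60 | 1 |
| noon | 3.00 | 63 | 0 |
| noon | 4.00 | 61 | 2 |
| winter | 0.333 | 9 | 49 |
| winter | 0.500 | 14 | 30 |
| winter | 0.833 | 19 | 11 |
| winter | 1.67 | 31 | 1 |
| winter | 2.50 | 28 | 1 |
| winter | 4.00 | 34 | 4 |

(scatter of a reading: 2 percentage points)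

- at the start none of D is in solution

In the winter run L reads 1% by 1.67 d, and Z then scatters about a plateau. So 8.0 d asks for the plateau Y, the overall selectivity for Z, as a share of the charge. But the plateau readings differ: noon averages 60.6% and winter 31.0%, so in the winter run, with the larger charge, less of the L charged ends as Z.

My own reckoning draws the simplest falling curve through these two points, Y = Yd·c*/(c* + Lc), with Lc the charge and Yd the dilute limit of Y. Solving gives 0.112 M for c*, the yield-halving charge, at which Y stands at half of Yd, and 67.1% for Yd. On this curve Y falls as the charge rises, which ranks the flasks by charge: zeta gets 59.2% and beta 24.0%. At 0.833 d, winter reads Z at 19%, below its plateau average, while noon reads 59% as early as 0.625 d, so I keep the same ranking at 20 h.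

The forecast gives zeta > theta > alpha > eta > beta at 8.0 d and zeta > theta > alpha > eta > beta at 20 h, with 59% (55% to 62%) and 24% (18% to 28%), on the ground that “Yield falls with charge”. It rests on the same two runs as my reckoning, so their agreement tests nothing.

The flasks give zeta > theta > alpha > eta > beta at 8.0 d and zeta > theta > alpha > eta > beta at 20 h, with zeta at 59.0% and beta at 24.5%. With the time held, zeta's Z moves 5 points, past the forecast's range, at a charge of 0.00581 M or 0.0256 M. With c* at 0.112 M, eta at 0.10 M should reach 35.4%, and it gives 34.7%.

    2 L → G (k = 2.50 × 10⁻⁶ /M/min)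
    L → X (k = 0.00120 /min)
    L + Q → Z (k = 0.780 /M/min)
    D ⇌ Q, rate k4*(csat - [Q]) (kL = 0.00540 /min)

For the neighbour of beta charged with 0.80 M of L, c* gives 8.22%. The computed flask holds 10.2% of Z, more than the curve.

(The runs come from a simulation for substances that don't exist; the scatter is artificial.)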